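The tetrahydropyran ring is disconnected at O1–C2 and C5–C6, the retron of a hetero-Diels–Alder reaction between an aldehyde and a 2-silyloxydiene. One catalytic asymmetric cycloaddition unites two achiral guaiacyl halves, closes the ring by bonding the aldehyde oxygen (O1) to the benzylic diene terminus (C2), and sets C2 and C6 cis. It exploits the C4 oxygen lying 1,3 to C2 and C6, the diequatorial C2-aryl/C6-phenethyl pair flanking O1, and the electron-rich aryl ring on C2, which stabilises charge where O1 bonds. The precursors are the bis-silylated dienol ether of dehydrozingerone and a 3-arylpropanal. The locked pyranone chair then relays the axial C4 hydroxyl.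

Key step: step 4

Assumption: the sense of induction of CrCl(L*) is extrapolated from its behaviour with other unbranched aliphatic aldehydes. Should the opposite sense be found, the equally available complex of the (1S,2R)-ligand is used and nothing else changes.

Notation: ring atoms are O1, C2 (aryl), C3, C4 (oxygen), C5 and C6 (phenethyl). TBS = tert-butyldimethylsilyl. CrCl(L*) = chloro[(1R,2S)-1-{[3-(1-adamantyl)-5-methyl-2-oxidobenzylidene]amino}indan-2-olato]chromium. This is the complex of trivalent chromium with the dianion of the Schiff base H2L*, made from (1R,2S)-1-aminoindan-2-ol and 3-(1-adamantyl)-2-hydroxy-5-methylbenzaldehyde.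

Step 1
Reactants: 1 dehydrozingerone, (E)-4-(4-hydroxy-3-methoxyphenyl)but-3-en-2-one
Product: 2 (E)-1-[4-(TBS-oxy)-3-methoxyphenyl]-3-(TBS-oxy)buta-1,3-diene
Conditions: TBSOTf (2.3 equiv), Et3N (3.5 equiv), CH2Cl2, 0 °C
Reagents that add atoms: tert-butyldimethylsilyl triflate, CC(C)(C)[Si](C)(C)OS(=O)(=O)C(F)(F)F
Why: Soft enolisation and silylation: the silyl triflate caps the phenol and activates the ketone oxygen, and Et3N removes a proton from the methyl group, the only enolisable position, which should give the 2-silyloxydiene with the (E)-styryl geometry untouched.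

Step 2
Reactants: 3 methyl 3-(4-hydroxy-3-methoxyphenyl)propanoate (methyl dihydroferulate)
Product: 4 methyl 3-[4-(TBS-oxy)-3-methoxyphenyl]propanoate
Conditions: TBSCl, imidazole, DMF, rt
Reagents that add atoms: tert-butyldimethylsilyl chloride, CC(C)(C)[Si](C)(C)Cl
Why: Imidazole-promoted O-silylation of the only acidic OH masks the phenol against the hydride and Lewis acid steps that follow.

Step 3
Reactants: 4 methyl 3-[4-(TBS-oxy)-3-methoxyphenyl]propanoate
Product: 5 3-[4-(TBS-oxy)-3-methoxyphenyl]propanal
Conditions: i-Bu2AlH (1.1 equiv), toluene, −78 °C; MeOH, then aq potassium sodium tartrate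
Reagents that add atoms: none
Why: Partial ester reduction: the aluminium hemiacetal persists at −78 °C and collapses to the aldehyde only on quench, and the aryl silyl ether is inert to the reagent.

Step 4
Reactants: 2 (E)-1-[4-(TBS-oxy)-3-methoxyphenyl]-3-(TBS-oxy)buta-1,3-diene; 5 3-[4-(TBS-oxy)-3-methoxyphenyl]propanal
Product: 7 (2S,6S)-2-[4-(TBS-oxy)-3-methoxyphenyl]-6-{2-[4-(TBS-oxy)-3-methoxyphenyl]ethyl}tetrahydro-4H-pyran-4-one, via silyl enol ether cycloadduct 6 (not isolated)
Conditions: CrCl(L*) (7.5 mol %), 4 Å MS, neat, rt; then TFA (cat.), wet CH2Cl2, 0 °C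
Reagents that add atoms: none
Why: CrCl(L*), a chiral Lewis acid of trivalent chromium, binds the carbonyl oxygen of 5, and diene 2 adds in a concerted but asynchronous [4+2] hetero-Diels–Alder reaction in which its enol-silane CH2 bonds to the carbonyl carbon (C5–C6) while the carbonyl oxygen bonds to the aryl-bearing terminus (O1–C2). The closest known reaction type is the asymmetric hetero-Diels–Alder reaction of 4-substituted 2-silyloxy-1,3-dienes with unbranched aliphatic aldehydes under tridentate Schiff-base chromium catalysis, and 4-aryl-2-silyloxydienes are established partners in such cycloadditions. The one ring formed, the six-membered oxacycle, is closed by intermolecular [4π+2π] cycloaddition; should a stepwise Mukaiyama aldol path intervene, the acid treatment closes the same O1–C2 bond by 6-endo-trig oxa-Michael addition, so both paths should converge on 7. C6 is controlled by the catalyst, which leaves the Re face of the bound aldehyde open, and C2 is controlled relative to C6 by the endo transition state of the (E)-diene, which places both ring hydrogens on one face (2,6-cis); this is also the thermodynamic isomer, so reversible opening of the activated C2–O1 bond corrects rather than erodes it while C6 stays untouched. Regioselectivity is secured by the 2-silyloxy group, which makes the CH2 terminus the only nucleophilic carbon, and by the 4-silyloxy-3-methoxyphenyl ring, which stabilises the developing positive charge at C2; the absence of allylic C–H bonds in 2 excludes a carbonyl-ene path, and the silyl ethers keep the phenols from quenching diene or catalyst. Catalytic acid in wet solvent then protonates only the enol silane carbon C3 of 6, since aryl silyl ethers hydrolyse far more slowly.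

Step 5
Reactants: 7 (2S,6S)-2-[4-(TBS-oxy)-3-methoxyphenyl]-6-{2-[4-(TBS-oxy)-3-methoxyphenyl]ethyl}tetrahydro-4H-pyran-4-one
Product: 9 (2S,4S,6S)-2-(4-hydroxy-3-methoxyphenyl)-6-[2-(4-hydroxy-3-methoxyphenyl)ethyl]tetrahydro-2H-pyran-4-ol (target), via bis-silyl axial alcohol 8 (not isolated)
Conditions: LiBH(s-Bu)3 (L-Selectride, 1.5 equiv), THF, −78 °C; AcOH (4 equiv); then n-Bu4NF (6 equiv), 0 °C to rt
Reagents that add atoms: none
Why: Diastereoselective ketone reduction by a bulky borohydride: the 2,6-diequatorial chair of 7 forces the hydride onto the equatorial trajectory and should give the axial (4S)-alcohol trans to both ring substituents, after which acetic-acid-buffered fluoride desilylation frees both phenols without disturbing the benzylic ring ether.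

Compound list
1 | dehydrozingerone, (E)-4-(4-hydroxy-3-methoxyphenyl)but-3-en-2-one | CC(=O)/C=C/c1ccc(O)c(OC)c1 | starting material
2 | (E)-1-[4-(TBS-oxy)-3-methoxyphenyl]-3-(TBS-oxy)buta-1,3-diene | C=C(O[Si](C)(C)C(C)(C)C)/C=C/c1ccc(O[Si](C)(C)C(C)(C)C)c(OC)c1 | intermediate
3 | methyl 3-(4-hydroxy-3-methoxyphenyl)propanoate | COC(=O)CCc1ccc(O)c(OC)c1 | starting material
4 | methyl 3-[4-(TBS-oxy)-3-methoxyphenyl]propanoate | COC(=O)CCc1ccc(O[Si](C)(C)C(C)(C)C)c(OC)c1 | intermediate
5 | 3-[4-(TBS-oxy)-3-methoxyphenyl]propanal | O=CCCc1ccc(O[Si](C)(C)C(C)(C)C)c(OC)c1 | intermediate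
6 | (2S,6S)-4-(TBS-oxy)-2-[4-(TBS-oxy)-3-methoxyphenyl]-6-{2-[4-(TBS-oxy)-3-methoxyphenyl]ethyl}-5,6-dihydro-2H-pyran (cycloadduct, not isolated) | COc1cc(CC[C@H]2CC(O[Si](C)(C)C(C)(C)C)=C[C@@H](c3ccc(O[Si](C)(C)C(C)(C)C)c(OC)c3)O2)ccc1O[Si](C)(C)C(C)(C)C | intermediate
7 | (2S,6S)-2-[4-(TBS-oxy)-3-methoxyphenyl]-6-{2-[4-(TBS-oxy)-3-methoxyphenyl]ethyl}tetrahydro-4H-pyran-4-one (2,6-cis) | COc1cc(CC[C@H]2CC(=O)C[C@@H](c3ccc(O[Si](C)(C)C(C)(C)C)c(OC)c3)O2)ccc1O[Si](C)(C)C(C)(C)C | intermediate
8 | (2S,4S,6S)-2-[4-(TBS-oxy)-3-methoxyphenyl]-6-{2-[4-(TBS-oxy)-3-methoxyphenyl]ethyl}tetrahydro-2H-pyran-4-ol (axial OH, not isolated) | COc1cc(CC[C@H]2C[C@H](O)C[C@@H](c3ccc(O[Si](C)(C)C(C)(C)C)c(OC)c3)O2)ccc1O[Si](C)(C)C(C)(C)C | intermediate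
9 | (2S,4S,6S)-2-(4-hydroxy-3-methoxyphenyl)-6-[2-(4-hydroxy-3-methoxyphenyl)ethyl]tetrahydro-2H-pyran-4-ol | COc1cc(CC[C@H]2C[C@H](O)C[C@@H](c3ccc(O)c(OC)c3)O2)ccc1O | target

Total step count: 5. Longest linear sequence: 4 steps (3 → 4 → 5 → 7 → 9).

Steps most likely to fail

1. Step 4. What may go wrong:
- The cycloaddition may be slow, because the diene gives up its styrene conjugation.
- The diene may be lost by hydrolysis over the long reaction time.
- The enantiofacial discrimination may be weak.

The fallback sets out from 1 and 5 and returns at 7, making the two bonds one after the other. Phenol 1 is silylated with TBSCl and imidazole to (E)-4-[4-(TBS-oxy)-3-methoxyphenyl]but-3-en-2-one F1. Its boron enolate is formed with Ipc2BCl and Et3N in Et2O at −78 °C, using the reagent antipode that attacks the Re face of 5. An asymmetric boron aldol reaction of this enolate with 5 gives (1E,5S)-1,7-bis[4-(TBS-oxy)-3-methoxyphenyl]-5-hydroxyhept-1-en-3-one F2. Amberlyst-15 in CH2Cl2 then closes O1–C2 by reversible 6-endo-trig oxa-Michael addition, under thermodynamic control, to the cis-pyranone 7.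

2. Step 5. What may go wrong:
- The preference for equatorial hydride delivery may be incomplete.
- The benzylic C2–O1 bond may open when phenoxide is released by fluoride in the same flask.

The fallback sets out from 7 and returns at 8. NaBH4 in MeOH at −20 °C attacks axially and should give the all-cis (2S,4R,6S)-equatorial alcohol F3. A Mitsunobu reaction (PPh3, DIAD, 4-nitrobenzoic acid, toluene) inverts C4 to the axial (2S,4S,6S)-4-nitrobenzoate F4. Methanolysis (K2CO3, MeOH, 0 °C) gives 8, now isolated, which is desilylated in a separate operation with n-Bu4NF/AcOH to 9. Any aryl silyl ether lost during methanolysis only anticipates that last operation.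

3. Step 3. What may go wrong: the aluminium hemiacetal may collapse before the quench, which leads to over-reduction. The fallback sets out from 4 and returns at 5. Exhaustive reduction with i-Bu2AlH (2.5 equiv, CH2Cl2, 0 °C) gives 3-[4-(TBS-oxy)-3-methoxyphenyl]propan-1-ol F5. This alcohol is oxidised with Dess–Martin periodinane (NaHCO3, CH2Cl2, rt) to 5.

Further compounds
F1 | step 4 | (E)-4-[4-(TBS-oxy)-3-methoxyphenyl]but-3-en-2-one | CC(=O)/C=C/c1ccc(O[Si](C)(C)C(C)(C)C)c(OC)c1
F2 | step 4 | (1E,5S)-1,7-bis[4-(TBS-oxy)-3-methoxyphenyl]-5-hydroxyhept-1-en-3-one | COc1cc(CC[C@H](O)CC(=O)/C=C/c2ccc(O[Si](C)(C)C(C)(C)C)c(OC)c2)ccc1O[Si](C)(C)C(C)(C)C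
F3 | step 5 | (2S,4R,6S)-2-[4-(TBS-oxy)-3-methoxyphenyl]-6-{2-[4-(TBS-oxy)-3-methoxyphenyl]ethyl}tetrahydro-2H-pyran-4-ol (equatorial OH) | COc1cc(CC[C@H]2C[C@@H](O)C[C@@H](c3ccc(O[Si](C)(C)C(C)(C)C)c(OC)c3)O2)ccc1O[Si](C)(C)C(C)(C)C
F4 | step 5 | (2S,4S,6S)-2-[4-(TBS-oxy)-3-methoxyphenyl]-6-{2-[4-(TBS-oxy)-3-methoxyphenyl]ethyl}tetrahydro-2H-pyran-4-yl 4-nitrobenzoate (axial ester) | COc1cc(CC[C@H]2C[C@H](OC(=O)c3ccc([N+](=O)[O-])cc3)C[C@@H](c3ccc(O[Si](C)(C)C(C)(C)C)c(OC)c3)O2)ccc1O[Si](C)(C)C(C)(C)C
F5 | step 3 | 3-[4-(TBS-oxy)-3-methoxyphenyl]propan-1-ol | OCCCc1ccc(O[Si](C)(C)C(C)(C)C)c(OC)c1
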